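**Retrosynthetic overview**

- Target 15 ← bromo-dediazoniation at C4' ← nitro reduction ← bromination at C6' of nitrophenol 11. The C4' nitro group is a placeholder for the second ring B bromine.
- Structural feature: in ring B the C1'-OH is para to C4'-Br, and C4' lies between the two CH carbons C3' and C5'. C4' can therefore enter alone as the carbon of nitromethane 9, replacing the ring oxygen of 3-aryloxy-4-pyranone 8 (carbonyl carbon = C1', aryloxy carbon = C2').
- Pyranone 8 ← bis-enaminone 7 ← aryloxyacetone 4 and two equivalents of formamide acetal 5; 4 ← phenol 2 and chloroacetone 3; 2 ← dibromination of guaiacol 1.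
- Ring order: ring A is bought with guaiacol, the pyranone ring is built on its phenolic oxygen (step 4), and ring B is made from the pyranone (step 5).

Key step: step 5

Remark: the target has no stereocentre. The double-bond geometries written for 6, 7 and 10 are the expected ones and are lost in the ring closures.

**Route**

Step 1
Reactants: 1 2-methoxyphenol (guaiacol)
Product: 2 2,4-dibromo-6-methoxyphenol
Conditions: Br2 (2.05 equiv), CH2Cl2, 0 °C to rt
Reagents that add atoms: bromine, BrBr
Why: Electrophilic aromatic bromination in which the free hydroxyl outranks the methoxy group as director, so the two bromines should enter para and then ortho to the OH.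

Step 2
Reactants: 2 2,4-dibromo-6-methoxyphenol; 3 chloroacetone
Product: 4 1-(2,4-dibromo-6-methoxyphenoxy)propan-2-one
Conditions: K2CO3, KI (cat.), acetone, reflux
Reagents that add atoms: none
Why: Williamson ether synthesis, an SN2 displacement on a reactive alpha-halo ketone (iodide-assisted) by the phenoxide, which tolerates the two ortho substituents.

Step 3
Reactants: 4 1-(2,4-dibromo-6-methoxyphenoxy)propan-2-one; 5 N,N-dimethylformamide dimethyl acetal
Product: 7 (1Z,4E)-2-(2,4-dibromo-6-methoxyphenoxy)-1,5-bis(dimethylamino)penta-1,4-dien-3-one, via mono-enaminone 6 (not isolated)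
Conditions: 5 (6 equiv), neat, 110 then 140 °C, MeOH distilled off
Reagents that add atoms: none
Why: Aminomethylenation of both CH-acidic positions flanking the ketone by the formamide acetal, first at the aryloxy-bearing methylene to give 6 and then at the methyl group of this vinylogous amide; either order converges on 7.

Step 4
Reactants: 7 (1Z,4E)-2-(2,4-dibromo-6-methoxyphenoxy)-1,5-bis(dimethylamino)penta-1,4-dien-3-one
Product: 8 3-(2,4-dibromo-6-methoxyphenoxy)-4H-pyran-4-one
Conditions: 2 M aq. HCl, THF, 50 °C
Reagents that add atoms: water, O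
Why: Acid hydrolysis of one enaminone to the formyl enol, whose oxygen adds to the beta carbon of the other, protonated enaminone (6-endo-trig addition-elimination) and expels dimethylamine, giving the acid-stable 4-pyranone.

Step 5
Reactants: 8 3-(2,4-dibromo-6-methoxyphenoxy)-4H-pyran-4-one; 9 nitromethane
Product: 11 2-(2,4-dibromo-6-methoxyphenoxy)-4-nitrophenol, via ring-opened nitrodienone 10 (not isolated)
Conditions: KOtBu (2.5 equiv), 9 (3 equiv), tBuOH/THF, rt to 80 °C; then 1 M HCl
Reagents that add atoms: none
Why: The nitronate of 9 adds in conjugate fashion to the unsubstituted alpha carbon C6 of the vinylogous ester (forming C4'-C5'; addition at C2 would lead to the same arene), and the 2H-pyran adduct opens by loss of the ring oxygen as the enolate of a formyl ketone, giving 10 with a cis enone. The nitro-bearing carbon, deprotonated again, then attacks the formyl carbon in an intramolecular nitro-aldol (Henry) addition, closing ring B in 6-exo-trig mode and forming C3'-C4'; loss of water and tautomerization give the 4-nitrophenolate, which makes the sequence irreversible. The closest known reaction type is the conversion of 4-pyranones and pyrylium salts into 4-nitrophenols and nitroarenes with nitromethane and KOtBu. No stereocentre is formed. The step needs chemoselectivity for the pyranone over ring A, which should hold because the ring A bromides have no activating group for substitution by a nitronate and are not converted to an aryne by KOtBu in tBuOH at this temperature. The diaryl ether oxygen sits on the alpha carbon C3 of the enone and cannot be lost by beta-elimination.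

Step 6
Reactants: 11 2-(2,4-dibromo-6-methoxyphenoxy)-4-nitrophenol
Product: 12 2-bromo-6-(2,4-dibromo-6-methoxyphenoxy)-4-nitrophenol
Conditions: Br2 (1.0 equiv), NaOAc, AcOH, rt
Reagents that add atoms: bromine, BrBr
Why: Electrophilic aromatic bromination at C6', the only position that is ortho to the hydroxyl and meta to the nitro group, reacting through the buffered phenol/phenolate faster than the doubly brominated and hindered ring A.

Step 7
Reactants: 12 2-bromo-6-(2,4-dibromo-6-methoxyphenoxy)-4-nitrophenol
Product: 13 4-amino-2-bromo-6-(2,4-dibromo-6-methoxyphenoxy)phenol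
Conditions: Fe powder, AcOH/EtOH, 60 °C, under N2; used directly
Reagents that add atoms: none
Why: Béchamp-type dissolving-metal reduction of the nitro group by electron transfer from iron, which leaves aryl bromides and the diaryl ether untouched where catalytic hydrogenation would risk hydrodebromination.

Step 8
Reactants: 13 4-amino-2-bromo-6-(2,4-dibromo-6-methoxyphenoxy)phenol
Product: 15 2,4-dibromo-6-(2,4-dibromo-6-methoxyphenoxy)phenol, via arenediazonium bromide 14 (not isolated)
Conditions: NaNO2, 48% aq. HBr, MeCN, 0 °C; then CuBr (0.2 equiv), 48% aq. HBr, 60 °C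
Reagents that add atoms: hydrobromic acid, Br; sodium nitrite, [Na+].[O-]N=O
Why: Diazotization followed by Sandmeyer bromination, in which CuBr reduces the diazonium ion to an aryl radical that takes up bromine at C4'; the strongly acidic medium should keep the 4-hydroxybenzenediazonium ion protonated so that it does not collapse to a quinone diazide.

**Compound list**

1 | 2-methoxyphenol (guaiacol) | COc1ccccc1O | starting material
2 | 2,4-dibromo-6-methoxyphenol | COc1cc(Br)cc(Br)c1O | intermediate
3 | chloroacetone | CC(=O)CCl | starting material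
4 | 1-(2,4-dibromo-6-methoxyphenoxy)propan-2-one | COc1cc(Br)cc(Br)c1OCC(C)=O | intermediate
5 | N,N-dimethylformamide dimethyl acetal | COC(OC)N(C)C | starting material
6 | (3Z)-3-(2,4-dibromo-6-methoxyphenoxy)-4-(dimethylamino)but-3-en-2-one (mono-enaminone, not isolated) | CC(=O)/C(Oc1c(Br)cc(Br)cc1OC)=C/N(C)C | intermediate
7 | (1Z,4E)-2-(2,4-dibromo-6-methoxyphenoxy)-1,5-bis(dimethylamino)penta-1,4-dien-3-one | CN(C)/C=C/C(=O)/C(Oc1c(Br)cc(Br)cc1OC)=C/N(C)C | intermediate
8 | 3-(2,4-dibromo-6-methoxyphenoxy)-4H-pyran-4-one | COc1cc(Br)cc(Br)c1OC1=COC=CC1=O | intermediate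
9 | nitromethane | C[N+](=O)[O-] | starting material
10 | (1E,4Z)-2-(2,4-dibromo-6-methoxyphenoxy)-1-hydroxy-6-nitrohexa-1,4-dien-3-one (ring-opened nitrodienone, present as its potassium salt, not isolated) | O/C=C(/Oc1c(Br)cc(Br)cc1OC)C(=O)/C=C\C[N+](=O)[O-] | intermediate
11 | 2-(2,4-dibromo-6-methoxyphenoxy)-4-nitrophenol | COc1cc(Br)cc(Br)c1Oc1cc([N+](=O)[O-])ccc1O | intermediate
12 | 2-bromo-6-(2,4-dibromo-6-methoxyphenoxy)-4-nitrophenol | COc1cc(Br)cc(Br)c1Oc1cc([N+](=O)[O-])cc(Br)c1O | intermediate
13 | 4-amino-2-bromo-6-(2,4-dibromo-6-methoxyphenoxy)phenol | COc1cc(Br)cc(Br)c1Oc1cc(N)cc(Br)c1O | intermediate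
14 | 3-bromo-5-(2,4-dibromo-6-methoxyphenoxy)-4-hydroxybenzenediazonium bromide (not isolated) | COc1cc(Br)cc(Br)c1Oc1cc([N+]#N)cc(Br)c1O.[Br-] | intermediate
15 | 2,4-dibromo-6-(2,4-dibromo-6-methoxyphenoxy)phenol | COc1cc(Br)cc(Br)c1Oc1cc(Br)cc(Br)c1O | target

**Step count**

Total steps: 8. Longest linear sequence: 8 steps, from guaiacol 1 to target 15.

**Steps most likely to fail**

Step 5. The pyranone is free at both alpha carbons, so alkoxide-induced ring opening and oligomerization may outrun the nitro-aldol closure, or the formyl enolate of 10 may be too unreactive to accept the nitronate carbon. The fallback gives up the ring exchange and attaches ring B as a preformed benzene. It sets out from phenol 2. Nucleophilic aromatic substitution on commercial 4-bromo-2-fluorobenzaldehyde (K2CO3, DMAc, 110 °C) should give 4-bromo-2-(2,4-dibromo-6-methoxyphenoxy)benzaldehyde F1. Baeyer-Villiger (Dakin-type) oxidation with mCPBA in CH2Cl2 should give 4-bromo-2-(2,4-dibromo-6-methoxyphenoxy)phenyl formate F2. Hydrolysis with aqueous NaOH in THF should give 4-bromo-2-(2,4-dibromo-6-methoxyphenoxy)phenol F3. Bromination ortho to the hydroxyl (Br2, NaOAc, AcOH, rt) comes back to the route at target 15.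

Step 8. Nitrous acid may oxidize the electron-rich 4-aminophenol to quinone-type material, or the diazonium ion may deprotonate to a quinone diazide that resists bromine transfer. The fallback masks the phenol before the nitro group is reduced and runs the dediazoniation without water. It sets out from 12. Acylation (pivaloyl chloride, Et3N, DMAP cat., CH2Cl2) should give 2-bromo-6-(2,4-dibromo-6-methoxyphenoxy)-4-nitrophenyl pivalate F4. Reduction with Fe powder in AcOH/EtOH should give 4-amino-2-bromo-6-(2,4-dibromo-6-methoxyphenoxy)phenyl pivalate F5. Treatment with tert-butyl nitrite and CuBr2 in MeCN (0 to 60 °C) should pass through 3-bromo-5-(2,4-dibromo-6-methoxyphenoxy)-4-(pivaloyloxy)benzenediazonium bromide F6 and give 2,4-dibromo-6-(2,4-dibromo-6-methoxyphenoxy)phenyl pivalate F7. Methanolysis (K2CO3, MeOH, rt) comes back to the route at target 15.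

Step 3. The second condensation, at the methyl group of the vinylogous amide, may stall at the mono-enaminone, or the material may decompose at the temperature the second condensation needs. The fallback replaces the second aminomethylenation by a Claisen formylation of a lithium enolate. It sets out from 4. One equivalent of 5 in toluene at 80 °C should stop at mono-enaminone 6, which is isolated. Deprotonation at the methyl group with LiN(SiMe3)2 in THF at -78 °C and trapping with ethyl formate should give (4Z)-4-(2,4-dibromo-6-methoxyphenoxy)-5-(dimethylamino)-3-oxopent-4-enal F8. Trifluoroacetic acid in CH2Cl2 at rt should then close the ring with loss of dimethylamine and come back to the route at pyranone 8.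

**Further compounds**

F1 | step 5 | 4-bromo-2-(2,4-dibromo-6-methoxyphenoxy)benzaldehyde | COc1cc(Br)cc(Br)c1Oc1cc(Br)ccc1C=O
F2 | step 5 | 4-bromo-2-(2,4-dibromo-6-methoxyphenoxy)phenyl formate | COc1cc(Br)cc(Br)c1Oc1cc(Br)ccc1OC=O
F3 | step 5 | 4-bromo-2-(2,4-dibromo-6-methoxyphenoxy)phenol | COc1cc(Br)cc(Br)c1Oc1cc(Br)ccc1O
F4 | step 8 | 2-bromo-6-(2,4-dibromo-6-methoxyphenoxy)-4-nitrophenyl pivalate | COc1cc(Br)cc(Br)c1Oc1cc([N+](=O)[O-])cc(Br)c1OC(=O)C(C)(C)C
F5 | step 8 | 4-amino-2-bromo-6-(2,4-dibromo-6-methoxyphenoxy)phenyl pivalate | COc1cc(Br)cc(Br)c1Oc1cc(N)cc(Br)c1OC(=O)C(C)(C)C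
F6 | step 8 | 3-bromo-5-(2,4-dibromo-6-methoxyphenoxy)-4-(pivaloyloxy)benzenediazonium bromide | COc1cc(Br)cc(Br)c1Oc1cc([N+]#N)cc(Br)c1OC(=O)C(C)(C)C.[Br-]
F7 | step 8 | 2,4-dibromo-6-(2,4-dibromo-6-methoxyphenoxy)phenyl pivalate | COc1cc(Br)cc(Br)c1Oc1cc(Br)cc(Br)c1OC(=O)C(C)(C)C
F8 | step 3 | (4Z)-4-(2,4-dibromo-6-methoxyphenoxy)-5-(dimethylamino)-3-oxopent-4-enal | O=CCC(=O)/C(Oc1c(Br)cc(Br)cc1OC)=C/N(C)C
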